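## Retrosynthetic overview

- Locants count along the chain from the furan: furan C3–C5H2–C6H2–C7H=C8(Me)–C9H2–C10H(OAc)–C11H=C12(Me)–C13H2–C14H2–C15H(OH)–C16(Me)(O)–C17H2–C18H2–C19(=O)–O; the γ-lactone ring is O–C16–C17–C18–C19.
- Key disconnection C9–C10. The enabling feature is that the C10 carbinol carbon is homoallylic to the methyl-bearing C7=C8 alkene (O–C10–C9–C8(Me)=C7) and allylic to C11=C12. This is the retron of a transposing allylboration of a C10 enal by a β-methallyl boronate with boron on a stereogenic C7. One event makes the C9–C10 bond, the (S)-C10 centre and the E-C7=C8 alkene.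
- Right half (C10–C19) from geranyl acetate: epoxide to allylic alcohol, Johnson–Claisen rearrangement to the E-C15=C16 enoate, then Shi epoxidation and invertive 5-exo lactonisation. This sets C15/C16 and closes the γ-lactone ring, the only ring formed in the route.
- Left half (furan–C9): the furan ring is bought as 3-bromofuran and extended with oxetane; lithiation–borylation with isopropenyl-Bpin sets the C7–B centre that is relayed to C10.
- End game: acetylation of the C10 hydroxyl and removal of the C15 silyl ether.

Key step: step 11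

Remark (assumption): building blocks whose carbon atoms end in the skeleton are numbered as reactants; other reagents stand under "Reagents that add atoms", also where their atoms stay only in a numbered, non-isolated intermediate.

## Route

Step 1
Reactants: 1 geranyl acetate
Product: 2 6,7-epoxygeranyl acetate (racemic)
Conditions: mCPBA (1.05 equiv), NaHCO3, CH2Cl2, 0 °C
Reagents that add atoms: 3-chloroperbenzoic acid, OOC(=O)c1cccc(Cl)c1
Why: Prilezhaev epoxidation should be selective for the electron-rich C15=C16 alkene because C11=C12 is deactivated by the allylic acetate at C10; the new stereocentre is racemic and is erased in step 3.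

Step 2
Reactants: 2 6,7-epoxygeranyl acetate (racemic)
Product: 3 (2E)-6-hydroxy-3,7-dimethylocta-2,7-dien-1-yl acetate (racemic)
Conditions: Al(OiPr)3 (1.5 equiv), toluene, 110 °C; aq. work-up
Reagents that add atoms: none
Why: Al(OiPr)3-mediated isomerisation of a trisubstituted epoxide to an allylic alcohol (syn β-elimination through a cyclic transition state, aluminium on oxygen and isopropoxide removing a methyl proton) should open the epoxide at tertiary C16 and give the secondary C15 alcohol bearing an isopropenyl group.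

Step 3
Reactants: 3 (2E)-6-hydroxy-3,7-dimethylocta-2,7-dien-1-yl acetate (racemic); 4 triethyl orthoacetate
Product: 6 ethyl (4E,8E)-10-acetoxy-4,8-dimethyldeca-4,8-dienoate, via mixed ketene acetal 5 (not isolated)
Conditions: 4 (excess), EtCO2H (cat.), 140 °C, ethanol distilled off
Reagents that add atoms: none
Why: Johnson–Claisen rearrangement of ketene acetal 5 through a chair with the side chain equatorial should form the C17–C18 bond, give the E-trisubstituted C15=C16 alkene and deliver the ester arm that becomes C18–C19.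

Step 4
Reactants: 6 ethyl (4E,8E)-10-acetoxy-4,8-dimethyldeca-4,8-dienoate
Product: 8 (2E,6R)-6-hydroxy-3-methyl-6-[(2S)-2-methyl-5-oxooxolan-2-yl]hex-2-en-1-yl acetate, via epoxy ester 7 (not isolated)
Conditions: D-fructose-derived Shi ketone (30 mol %), KHSO5 (as Oxone, 2KHSO5·KHSO4·K2SO4), K2CO3, Bu4NHSO4 (cat.), MeCN/dimethoxymethane/aq. Na2B4O7 buffer, 0 °C; extractive work-up; then CSA (20 mol %), CH2Cl2, H2O (2 equiv), 0 °C to rt
Reagents that add atoms: potassium peroxymonosulfate, [K+].[O-]S(=O)(=O)OO (epoxide oxygen, later the C15 hydroxyl oxygen); water, O (lactone carbonyl oxygen)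
Why: Shi epoxidation (chiral dioxirane, spiro transition state) should attack only the electron-rich C15=C16 alkene and set the (15R,16R)-epoxide under catalyst control, after which acid-catalysed 5-exo opening at tertiary C16 by the ester carbonyl, with inversion at C16 and retention at C15 (water then releases ethanol), should close the γ-lactone ring with the (15R,16S) diad.

Step 5
Reactants: 8 (2E,6R)-6-hydroxy-3-methyl-6-[(2S)-2-methyl-5-oxooxolan-2-yl]hex-2-en-1-yl acetate
Product: 9 (2E,6R)-3-methyl-6-[(2S)-2-methyl-5-oxooxolan-2-yl]-6-(triethylsilyloxy)hex-2-en-1-yl acetate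
Conditions: TESOTf, 2,6-lutidine, CH2Cl2, −78 to 0 °C
Reagents that add atoms: triethylsilyl trifluoromethanesulfonate, CC[Si](CC)(CC)OS(=O)(=O)C(F)(F)F
Why: Silyl ether formation with the reactive triflate should protect the hindered C15 hydroxyl, so that it stays silent in the allylboration and is told apart from the C10 hydroxyl that is acetylated later.

Step 6
Reactants: 9 (2E,6R)-3-methyl-6-[(2S)-2-methyl-5-oxooxolan-2-yl]-6-(triethylsilyloxy)hex-2-en-1-yl acetate
Product: 10 (5S)-5-[(1R,4E)-6-hydroxy-4-methyl-1-(triethylsilyloxy)hex-4-en-1-yl]-5-methyloxolan-2-one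
Conditions: K2CO3 (0.2 equiv), MeOH, 0 °C
Reagents that add atoms: none
Why: Base-catalysed transesterification (methanolysis) should remove the unhindered primary allylic acetate much faster than it touches the silyl ether or the hindered γ-lactone, which would in any case re-close.

Step 7
Reactants: 10 (5S)-5-[(1R,4E)-6-hydroxy-4-methyl-1-(triethylsilyloxy)hex-4-en-1-yl]-5-methyloxolan-2-one
Product: 11 (2E,6R)-3-methyl-6-[(2S)-2-methyl-5-oxooxolan-2-yl]-6-(triethylsilyloxy)hex-2-enal
Conditions: MnO2 (excess), CH2Cl2, rt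
Reagents that add atoms: none
Why: MnO2 oxidation is selective for allylic alcohols and should give the E-enal without touching the lactone or silyl ether and without E/Z isomerisation.

Step 8
Reactants: 12 3-bromofuran; 13 oxetane
Product: 15 3-(furan-3-yl)propan-1-ol, via 3-furyllithium 14 (not isolated)
Conditions: nBuLi, THF, −78 °C; then 13, BF3·OEt2, −78 °C; aq. NH4Cl
Reagents that add atoms: n-butyllithium, CCCC[Li] (its lithium stands only in intermediate 14; no atom of it remains in 15)
Why: Bromine–lithium exchange at −78 °C should give 3-furyllithium without scrambling to the 2-lithio isomer, and BF3-promoted SN2 ring opening of oxetane by the organolithium should deliver the three-carbon alcohol (C5–C7) directly.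

Step 9
Reactants: 15 3-(furan-3-yl)propan-1-ol
Product: 16 3-(furan-3-yl)propyl N,N-diisopropylcarbamate
Conditions: iPr2NCOCl, Et3N, CH2Cl2, reflux
Reagents that add atoms: N,N-diisopropylcarbamoyl chloride, CC(C)N(C(C)C)C(Cl)=O
Why: Carbamoylation (O-acylation with a carbamoyl chloride) installs the group that directs the α-lithiation of step 10 and then serves as the leaving group.

Step 10
Reactants: 16 3-(furan-3-yl)propyl N,N-diisopropylcarbamate; 17 isopropenylboronic acid pinacol ester
Product: 20 2-[(3R)-1-(furan-3-yl)-4-methylpent-4-en-3-yl]-4,4,5,5-tetramethyl-1,3,2-dioxaborolane, via lithiated carbamate 18 (not isolated), via boronate complex 19 (not isolated)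
Conditions: sBuLi, (−)-sparteine, Et2O, −78 °C, 5 h; 17, −78 °C, 1 h; then reflux, 12 h
Reagents that add atoms: sec-butyllithium, CCC(C)[Li] (its lithium stands only in intermediates 18 and 19; no atom of it remains in 20)
Why: Lithiation–borylation: sBuLi/(−)-sparteine should remove the pro-S proton next to the carbamate oxygen (directed deprotonation, expected to outrun furan metalation at −78 °C) to give configurationally stable 18, boron of 17 replaces lithium with retention, and the stereospecific 1,2-migration of the isopropenyl group with inversion and loss of the carbamate sets the C7–B centre as R.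

Step 11
Reactants: 20 2-[(3R)-1-(furan-3-yl)-4-methylpent-4-en-3-yl]-4,4,5,5-tetramethyl-1,3,2-dioxaborolane; 11 (2E,6R)-3-methyl-6-[(2S)-2-methyl-5-oxooxolan-2-yl]-6-(triethylsilyloxy)hex-2-enal
Product: 24 (5S)-5-[(1R,4E,6S,8E)-11-(furan-3-yl)-6-hydroxy-4,8-dimethyl-1-(triethylsilyloxy)undeca-4,8-dien-1-yl]-5-methyloxolan-2-one, via boronate complex 21 (not isolated), via borinic ester 22 (not isolated), via O-borinate 23 (not isolated)
Conditions: 20 (1.3 equiv), nBuLi (1.3 equiv), THF, −78 °C; TFAA (1.3 equiv), −78 °C; 11 (1.0 equiv), −78 °C to rt; aq. NaHCO3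
Reagents that add atoms: n-butyllithium, CCCC[Li], and trifluoroacetic anhydride, O=C(OC(=O)C(F)(F)F)C(F)(F)F (their atoms stand only in intermediates 21 to 23 and are lost on hydrolysis; none remains in 24)
Why: nBuLi converts boronic ester 20 into boronate complex 21, TFAA acylates one pinacol oxygen to give the more Lewis-acidic B-butyl borinic ester 22, and this adds 1,2 to enal 11 through a closed six-membered chair transition state with allylic transposition, so that C9 bonds to C10 while the C7–B bond becomes the C7=C8 double bond (borinate 23 is hydrolysed on work-up). The closest known reaction type is the allylboration of aldehydes with enantioenriched α-substituted β-methallyl pinacol boronic esters through borinic esters generated in the flask, which gives E-trisubstituted homoallylic alcohols with transfer of chirality. No ring of the target is closed; the only cycle is the transient chair. The new C10 centre is controlled by the C7–B centre of 20 (1,3-chirality transfer): with the C6 chain pseudo-equatorial at C7 and the enal residue equatorial, (R)-20 delivers C9 to the aldehyde face that gives (S)-C10, and the remote C15/C16 centres should have no say. The step needs E over Z at C7=C8, 1,2- over 1,4-addition and aldehyde over lactone selectivity: the larger butyl/alkoxy ligand set of the borinic ester penalises the axial C6 chain (which a slim pinacol ester would prefer because of allylic 1,2-strain with the C8 methyl and which leads to the Z isomer), boron allylation of enals is inherently 1,2, and nBuLi is consumed by boron before the lactone-bearing aldehyde is added.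

Step 12
Reactants: 24 (5S)-5-[(1R,4E,6S,8E)-11-(furan-3-yl)-6-hydroxy-4,8-dimethyl-1-(triethylsilyloxy)undeca-4,8-dien-1-yl]-5-methyloxolan-2-one
Product: 25 (5S)-5-[(1R,4E,6S,8E)-6-acetoxy-11-(furan-3-yl)-4,8-dimethyl-1-(triethylsilyloxy)undeca-4,8-dien-1-yl]-5-methyloxolan-2-one
Conditions: Ac2O, pyridine, DMAP (cat.), CH2Cl2, 0 °C to rt
Reagents that add atoms: acetic anhydride, CC(=O)OC(C)=O
Why: DMAP-catalysed acetylation (esterification) of the only free hydroxyl should give the C10 acetate with retention, because the C10–O bond is not touched.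

Step 13
Reactants: 25 (5S)-5-[(1R,4E,6S,8E)-6-acetoxy-11-(furan-3-yl)-4,8-dimethyl-1-(triethylsilyloxy)undeca-4,8-dien-1-yl]-5-methyloxolan-2-one
Product: 26 10-acetylirciformonin B
Conditions: HF·pyridine, pyridine, THF, 0 °C to rt
Reagents that add atoms: none
Why: Fluoride-mediated desilylation under buffered, nearly neutral conditions should free the C15 hydroxyl without ionising the allylic acetate, opening the lactone or harming the furan.

## Compound list

1 | geranyl acetate, (2E)-3,7-dimethylocta-2,6-dien-1-yl acetate | CC(C)=CCC/C(C)=C/COC(C)=O | starting material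
2 | 6,7-epoxygeranyl acetate, (2E)-5-(3,3-dimethyloxiran-2-yl)-3-methylpent-2-en-1-yl acetate, racemic | CC1(C)OC1CC/C(C)=C/COC(C)=O | intermediate
3 | (2E)-6-hydroxy-3,7-dimethylocta-2,7-dien-1-yl acetate, racemic | C=C(C)C(O)CC/C(C)=C/COC(C)=O | intermediate
4 | triethyl orthoacetate | CCOC(C)(OCC)OCC | starting material
5 | mixed ketene acetal, (2E)-6-[(1-ethoxyethenyl)oxy]-3,7-dimethylocta-2,7-dien-1-yl acetate, racemic | C=C(OCC)OC(CC/C(C)=C/COC(C)=O)C(C)=C | intermediate
6 | ethyl (4E,8E)-10-acetoxy-4,8-dimethyldeca-4,8-dienoate | CCOC(=O)CC/C(C)=C/CC/C(C)=C/COC(C)=O | intermediate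
7 | ethyl 3-[(2R,3R)-3-[(3E)-5-acetoxy-3-methylpent-3-en-1-yl]-2-methyloxiran-2-yl]propanoate | CCOC(=O)CC[C@@]1(C)O[C@@H]1CC/C(C)=C/COC(C)=O | intermediate
8 | (2E,6R)-6-hydroxy-3-methyl-6-[(2S)-2-methyl-5-oxooxolan-2-yl]hex-2-en-1-yl acetate | CC(=O)OC/C=C(\C)CC[C@@H](O)[C@]1(C)CCC(=O)O1 | intermediate
9 | (2E,6R)-3-methyl-6-[(2S)-2-methyl-5-oxooxolan-2-yl]-6-(triethylsilyloxy)hex-2-en-1-yl acetate | CC(=O)OC/C=C(\C)CC[C@@H](O[Si](CC)(CC)CC)[C@]1(C)CCC(=O)O1 | intermediate
10 | (5S)-5-[(1R,4E)-6-hydroxy-4-methyl-1-(triethylsilyloxy)hex-4-en-1-yl]-5-methyloxolan-2-one | OC/C=C(\C)CC[C@@H](O[Si](CC)(CC)CC)[C@]1(C)CCC(=O)O1 | intermediate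
11 | (2E,6R)-3-methyl-6-[(2S)-2-methyl-5-oxooxolan-2-yl]-6-(triethylsilyloxy)hex-2-enal | O=C/C=C(\C)CC[C@@H](O[Si](CC)(CC)CC)[C@]1(C)CCC(=O)O1 | intermediate
12 | 3-bromofuran | Brc1ccoc1 | starting material
13 | oxetane | C1COC1 | starting material
14 | 3-furyllithium | [Li]c1ccoc1 | intermediate
15 | 3-(furan-3-yl)propan-1-ol | OCCCc1ccoc1 | intermediate
16 | 3-(furan-3-yl)propyl N,N-diisopropylcarbamate | CC(C)N(C(C)C)C(=O)OCCCc1ccoc1 | intermediate
17 | isopropenylboronic acid pinacol ester, 4,4,5,5-tetramethyl-2-(prop-1-en-2-yl)-1,3,2-dioxaborolane | C=C(C)B1OC(C)(C)C(C)(C)O1 | starting material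
18 | (1S)-3-(furan-3-yl)-1-lithiopropyl N,N-diisopropylcarbamate, as its (−)-sparteine complex | [Li][C@@H](CCc1ccoc1)OC(=O)N(C(C)C)C(C)C | intermediate
19 | lithium boronate complex from 18 and 17 (boron in place of lithium, retention) | [Li+].C=C(C)[B-]1(OC(C)(C)C(C)(C)O1)[C@@H](CCc1ccoc1)OC(=O)N(C(C)C)C(C)C | intermediate
20 | 2-[(3R)-1-(furan-3-yl)-4-methylpent-4-en-3-yl]-4,4,5,5-tetramethyl-1,3,2-dioxaborolane | C=C(C)[C@@H](CCc1ccoc1)B1OC(C)(C)C(C)(C)O1 | intermediate
21 | lithium B-butyl boronate complex of 20 | [Li+].C=C(C)[C@@H](CCc1ccoc1)[B-]1(CCCC)OC(C)(C)C(C)(C)O1 | intermediate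
22 | B-butyl borinic ester, 2,3-dimethyl-3-(trifluoroacetoxy)butan-2-yl butyl[(3R)-1-(furan-3-yl)-4-methylpent-4-en-3-yl]borinate | C=C(C)[C@@H](CCc1ccoc1)B(CCCC)OC(C)(C)C(C)(C)OC(=O)C(F)(F)F | intermediate
23 | O-borinate of 24 (C10–O–B(butyl)–O–pinacol mono-trifluoroacetate) | CCCCB(OC(C)(C)C(C)(C)OC(=O)C(F)(F)F)O[C@H](/C=C(\C)CC[C@@H](O[Si](CC)(CC)CC)[C@]1(C)CCC(=O)O1)C/C(C)=C/CCc1ccoc1 | intermediate
24 | (5S)-5-[(1R,4E,6S,8E)-11-(furan-3-yl)-6-hydroxy-4,8-dimethyl-1-(triethylsilyloxy)undeca-4,8-dien-1-yl]-5-methyloxolan-2-one | O[C@H](/C=C(\C)CC[C@@H](O[Si](CC)(CC)CC)[C@]1(C)CCC(=O)O1)C/C(C)=C/CCc1ccoc1 | intermediate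
25 | (5S)-5-[(1R,4E,6S,8E)-6-acetoxy-11-(furan-3-yl)-4,8-dimethyl-1-(triethylsilyloxy)undeca-4,8-dien-1-yl]-5-methyloxolan-2-one | CC(=O)O[C@H](/C=C(\C)CC[C@@H](O[Si](CC)(CC)CC)[C@]1(C)CCC(=O)O1)C/C(C)=C/CCc1ccoc1 | intermediate
26 | 10-acetylirciformonin B, (5S)-5-[(1R,4E,6S,8E)-6-acetoxy-11-(furan-3-yl)-1-hydroxy-4,8-dimethylundeca-4,8-dien-1-yl]-5-methyloxolan-2-one | CC(=O)O[C@H](/C=C(\C)CC[C@@H](O)[C@]1(C)CCC(=O)O1)C/C(C)=C/CCc1ccoc1 | target

## Step count and risks

Total step count: 13 (steps 1 to 7 right half, steps 8 to 10 left half, steps 11 to 13 union and end game).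
Longest linear sequence: 10 steps (steps 1 to 7, then 11 to 13).

**Step 11 (key allylboration).** What may go wrong: erosion of E/Z selectivity if the chair with the C6 chain axial competes; incomplete conversion of the boronate complex into the borinic ester, so that the slow, Z-selective pinacol pathway takes over; electrophilic trifluoroacetylation of the furan by unconsumed anhydride; incomplete chirality transfer.

Fallback, setting out from 15 and 11 and coming back at 24: the olefin geometry is fixed before the coupling and C10 is set afterwards by catalyst control. Oxidation of 15 with Dess–Martin periodinane should give 3-(furan-3-yl)propanal F1. Wittig olefination with Ph3P=C(CH3)CO2Et should give ethyl (2E)-5-(furan-3-yl)-2-methylpent-2-enoate F2. Reduction with iBu2AlH should give (2E)-5-(furan-3-yl)-2-methylpent-2-en-1-ol F3. MsCl, LiCl and 2,4,6-collidine in DMF should give 3-[(3E)-5-chloro-4-methylpent-3-en-1-yl]furan F4. The allylbarium reagent made from F4 with activated barium (BaI2, lithium biphenylide, THF, −78 °C) should add to 11 at its α-carbon with retention of the E geometry (α-selective allylbarium carbonyl addition) to give (5S)-5-[(1R,4E,6RS,8E)-11-(furan-3-yl)-6-hydroxy-4,8-dimethyl-1-(triethylsilyloxy)undeca-4,8-dien-1-yl]-5-methyloxolan-2-one F5 as a mixture of C10 epimers. Dess–Martin oxidation should give (5S)-5-[(1R,4E,8E)-11-(furan-3-yl)-4,8-dimethyl-6-oxo-1-(triethylsilyloxy)undeca-4,8-dien-1-yl]-5-methyloxolan-2-one F6. Corey–Bakshi–Shibata reduction with the (R)-methyl oxazaborolidine and catecholborane at −78 °C, the C11=C12 alkenyl group acting as the large substituent, should return (S)-configured 24.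

**Step 10 (lithiation–borylation).** What may go wrong: competing metalation at the furan α-positions; incomplete 1,2-migration of the isopropenyl group; loss of enantiomeric purity if the lithiated carbamate warms before borylation.

Fallback, setting out from 12 (through 14) and coming back at 20: the C7–B centre is set by a catalytic cross-coupling instead of a deprotonation. 3-Furyllithium 14 and oxirane (BF3·OEt2, −78 °C) should give 2-(furan-3-yl)ethan-1-ol F7. Appel-type iodination (I2, PPh3, imidazole) should give 3-(2-iodoethyl)furan F8. Alkylation of lithiated bis(pinacolato)borylmethane (lithium 2,2,6,6-tetramethylpiperidide, THF, 0 °C) with F8 should give 2,2'-[3-(furan-3-yl)propane-1,1-diyl]bis(4,4,5,5-tetramethyl-1,3,2-dioxaborolane) F9. An enantiotopic-group-selective Suzuki–Miyaura coupling of F9 with 2-bromopropene (Pd(OAc)2, a TADDOL-derived phosphoramidite ligand, KOH, dioxane/H2O), with the ligand enantiomer chosen for the R product, should give 20 without any strong base meeting the furan.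

**Step 4 (epoxidation and lactonisation).** What may go wrong: incomplete discrimination between the two trisubstituted alkenes; insufficient facial selectivity of the dioxirane; partial loss of stereochemical fidelity at C16 (ionisation before ring closure) or competing intermolecular hydrolysis of the epoxide during lactonisation.

Fallback, setting out from 1 and coming back at 7: the epoxide is made by a hydroxyl-directed, reagent-controlled epoxidation. Allylic oxidation of the E-methyl group of 1 (SeO2 cat., tBuOOH, CH2Cl2) should give (2E,6E)-8-hydroxy-3,7-dimethylocta-2,6-dien-1-yl acetate F10. Sharpless asymmetric epoxidation (Ti(OiPr)4, D-(−)-diisopropyl tartrate, the tartrate enantiomer that gives (2R,3R)-epoxy alcohols from E-allylic alcohols, tBuOOH, 4 Å sieves, CH2Cl2, −20 °C) can only touch the allylic-alcohol alkene and should give [(2R,3R)-3-[(3E)-5-acetoxy-3-methylpent-3-en-1-yl]-2-methyloxiran-2-yl]methanol F11. Dess–Martin oxidation should give (2S,3R)-3-[(3E)-5-acetoxy-3-methylpent-3-en-1-yl]-2-methyloxirane-2-carbaldehyde F12. Wittig olefination with Ph3P=CHCO2Et should give ethyl (2E)-3-[(2R,3R)-3-[(3E)-5-acetoxy-3-methylpent-3-en-1-yl]-2-methyloxiran-2-yl]prop-2-enoate F13. Diimide reduction (2-nitrobenzenesulfonyl hydrazide, Et3N, rt), which prefers the disubstituted conjugated alkene over the trisubstituted one and leaves the epoxide alone, should give 7, which is then lactonised with CSA as in step 4. This removes the regio- and facial-selectivity risks; the lactonisation itself is unchanged.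

Further compounds
F1 | step 11 | 3-(furan-3-yl)propanal | O=CCCc1ccoc1
F2 | step 11 | ethyl (2E)-5-(furan-3-yl)-2-methylpent-2-enoate | CCOC(=O)/C(C)=C/CCc1ccoc1
F3 | step 11 | (2E)-5-(furan-3-yl)-2-methylpent-2-en-1-ol | OC/C(C)=C/CCc1ccoc1
F4 | step 11 | 3-[(3E)-5-chloro-4-methylpent-3-en-1-yl]furan | ClC/C(C)=C/CCc1ccoc1
F5 | step 11 | (5S)-5-[(1R,4E,6RS,8E)-11-(furan-3-yl)-6-hydroxy-4,8-dimethyl-1-(triethylsilyloxy)undeca-4,8-dien-1-yl]-5-methyloxolan-2-one (C10 epimer mixture) | OC(/C=C(\C)CC[C@@H](O[Si](CC)(CC)CC)[C@]1(C)CCC(=O)O1)C/C(C)=C/CCc1ccoc1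
F6 | step 11 | (5S)-5-[(1R,4E,8E)-11-(furan-3-yl)-4,8-dimethyl-6-oxo-1-(triethylsilyloxy)undeca-4,8-dien-1-yl]-5-methyloxolan-2-one | O=C(/C=C(\C)CC[C@@H](O[Si](CC)(CC)CC)[C@]1(C)CCC(=O)O1)C/C(C)=C/CCc1ccoc1
F7 | step 10 | 2-(furan-3-yl)ethan-1-ol | OCCc1ccoc1
F8 | step 10 | 3-(2-iodoethyl)furan | ICCc1ccoc1
F9 | step 10 | 2,2'-[3-(furan-3-yl)propane-1,1-diyl]bis(4,4,5,5-tetramethyl-1,3,2-dioxaborolane) | CC1(C)OB(OC1(C)C)C(CCc1ccoc1)B1OC(C)(C)C(C)(C)O1
F10 | step 4 | (2E,6E)-8-hydroxy-3,7-dimethylocta-2,6-dien-1-yl acetate | OC/C(C)=C/CC/C(C)=C/COC(C)=O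
F11 | step 4 | [(2R,3R)-3-[(3E)-5-acetoxy-3-methylpent-3-en-1-yl]-2-methyloxiran-2-yl]methanol | OC[C@@]1(C)O[C@@H]1CC/C(C)=C/COC(C)=O
F12 | step 4 | (2S,3R)-3-[(3E)-5-acetoxy-3-methylpent-3-en-1-yl]-2-methyloxirane-2-carbaldehyde | O=C[C@@]1(C)O[C@@H]1CC/C(C)=C/COC(C)=O
F13 | step 4 | ethyl (2E)-3-[(2R,3R)-3-[(3E)-5-acetoxy-3-methylpent-3-en-1-yl]-2-methyloxiran-2-yl]prop-2-enoate | CCOC(=O)/C=C/[C@@]1(C)O[C@@H]1CC/C(C)=C/COC(C)=O
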